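The data come from a simulation with constants of no real substance; scatter was added.

Product and the charge not yet turned always add up to the whole charge of starting material, so one number describes a run: the unturned fraction, u.

| setting | Monday's | Thursday's | noon | spring | winter | dawn | dusk | midnight |
|---|---|---|---|---|---|---|---|---|
| starting material | 2 mM (in portions, 4) | 2 mM (in portions, 4) | 2.0 mM (in portions, 4) | 2.0 mM (in portions, 4) | 2.0 mM (in portions, 4) | 2.0 mM (in portions, 4) | 2.0 mM (in portions, 4) | 2.0 mM (in portions, 4) |
| second substrate | 1.1 equiv | 1.1 equiv | 1.10 equiv | 1.10 equiv | 1.10 equiv | 1.10 equiv | 1.10 equiv | 1.10 equiv |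
| free enzyme | 0.0026 mol% | 0.023 mol% | 0.006 mol% | 0.01 mol% | 0.005 mol% | 0.03 mol% | 0.015 mol% | 0.003 mol% |
| added ligand | 0.27 µM | 0.27 µM | 0.27 µM | 0.27 µM | 0.27 µM | 0.27 µM | 0.27 µM | 0.27 µM |
| temperature | 20 °C | 31 °C | 25 °C | 25 °C | 25 °C | 25 °C | 25 °C | 25 °C |
| remark | run made earlier; portions every 40 s | run made earlier; portions every 40 s | the portions of starting material follow each other after 40 s, the first at the start | the portions of starting material follow each other after 40 s, the first at the start | the portions of starting material follow each other after 40 s, the first at the start | the portions of starting material follow each other after 40 s, the first at the start | the portions of starting material follow each other after 40 s, the first at the start | the portions of starting material follow each other after 40 s, the first at the start |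
| time |  |  | 2.5 min | 2.5 min | 2.5 min | 2.5 min | 2.5 min | 2.5 min |

| Monday's: time / s | Monday's: product / % | Thursday's: time / s | Thursday's: product / % |
|---|---|---|---|
| 10.0 | 1.1 | 15.0 | 5.9 |
| 12.0 | 1.2 | 30.0 | 10.3 |
| 20.0 | 0.4 | 50.0 | 18.1 |
| 30.0 | 0 | 60.0 | 22.0 |
| 50.0 | 0 | 80.0 | 30.2 |
| 60.0 | 2.0 | 90.0 | 31.5 |
| 120 | 5.1 | 120 | 39.4 |

(each reading ± 1 percentage point)

- all flasks from highest to lowest amount of product, in percent of the starting material charged, at 2.5 min (noon / spring / winter / dawn / dusk / midnight)
- the amount of product, in percent of the starting material charged of the flask you put first, at 2.5 min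
- the amount of product, in percent of the starting material charged of the flask you put last, at 2.5 min

Thursday's table is the one to read first. Its product goes from 22.0% at 60.0 s to 39.4% at 120 s, and over that doubling of time −ln u grows to twice its value. A rate proportional to enzyme and to u, a pseudo-first-order fall with the portions not told apart, grows in just that way, and this reading is taken as such a fall: integration gives −ln u = k·E·t, with E the enzyme charged in concentration and u counted against the whole charge.

Thursday's last reading gives k as 9070 M⁻¹ s⁻¹. Monday's table stays close to its scatter of 1 percentage point at first, so its last reading, 5.1% at 120 s, is the useful one, and it gives 8390 M⁻¹ s⁻¹. A scatter of 1 point on 5.1% covers that difference, although the runs stand at 20 °C and 31 °C and their enzyme lies on either side of the ligand, below it on Monday and above it on Thursday. The mean, 8730 M⁻¹ s⁻¹, is the enzyme-time constant: the exponent −ln u earned per unit of enzyme concentration and per second.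

My own reckoning takes this constant for 25 °C, which lies between the two runs. Product then climbs with loading, and dawn has more enzyme than any other flask, while midnight has less. At 2.5 min dawn should hold 54.4% and midnight 7.56%.

The forecast gives dawn > dusk > spring > noon > winter > midnight, with 55% on top and 8% at the bottom. It says “The two runs bracket a threshold”, whereas this reckoning uses one constant on both sides of the ligand, yet the two stand close in their numbers.

The simulation gives dawn > dusk > spring > noon > winter > midnight, with 56.3% and 9.33%.

    free enzyme → unfolded enzyme (k = 6.30 × 10⁻⁴ s⁻¹, Ea = 236 kJ mol⁻¹)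
    ternary complex → free enzyme + product (k = 160 s⁻¹, Ea = 62.0 kJ mol⁻¹)
    starting material + free enzyme ⇌ starting complex (K = 170 M⁻¹, k = 1.60 × 10⁶ M⁻¹ s⁻¹, Ea = 18.0 kJ mol⁻¹, ΔH = 2.00 kJ mol⁻¹)
    free enzyme + added ligand ⇌ idle complex (K = 4.00 × 10⁶ M⁻¹, k = 54000 M⁻¹ s⁻¹, Ea = 8.00 kJ mol⁻¹, ΔH = 3.00 kJ mol⁻¹)
    second substrate + starting complex ⇌ ternary complex (K = 820 M⁻¹, k = 7.50 × 10⁶ M⁻¹ s⁻¹, Ea = 16.0 kJ mol⁻¹, ΔH = −20.0 kJ mol⁻¹)
    (constants at 25 °C)

Put back into the constant, dawn's result gives 9200 M⁻¹ s⁻¹ and midnight's 10900 M⁻¹ s⁻¹, against 8730 M⁻¹ s⁻¹ from the runs. In midnight at 1.45 min, ternary complex falls back 57 times faster than it goes on to product, and at 2.50 min the ratio of its making to its using up stands at 1.00. A flask like midnight kept at 40 °C gives 3.03% and a constant of 3420 M⁻¹ s⁻¹, with unfolded enzyme at 93.5% of the catalyst charged.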